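**Retrosynthetic overview** (oxolane numbering: O1, C2 aryl, C3 CH2OH, C4 aroyl, C5 H2)

- 15 ⇐ base epimerisation at C4 (α to the ketone) of the all-cis ketone 14 ⇐ hydrolysis of the 1,3-dithiane of 13, which masks the ketone carbon through the route.
- 13 ⇐ closure of the oxolane ring by the bond from the ring oxygen to the benzylic carbon C2, made with C2 at the ketone oxidation level: γ-hydroxy aryl ketone 10 → hemiketal → 2-aryl oxolanylium ion → hydride, so that C2 is set by hydride delivery and not by equilibration of a benzylic cation.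
- Enabling feature: the ring oxygen sits on the CH2 group attached to C4 and is γ to C2, whereas the oxygen of the hydroxymethyl group on C3 is only β to C2. Only the first can reach C2 through a five-membered ring (the second would need an oxetane), the 3,4-dimethoxyphenyl group on C2 stabilises the cyclic oxocarbenium ion, and the substituents on C3 and C4 cover one face of that ion.
- 10 ⇐ benzylic oxidation of triol 9 ⇐ LiAlH4 opening of lactone 8 ⇐ one-pot conjugate addition–aldol reaction of lithiated dithiane 3 (from 1 and 2) with menthyloxybutenolide 4 and aldehyde 5; the acetal centre of 4 sets C4 and, through it, C3.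
- Rings: the bought butenolide ring is a temporary ring (opened in step 3); the oxolane ring is the only ring formed (step 5); both benzene rings are bought.

Key step: step 5

Remark: butenolide 4, the crystalline acetal of (−)-menthol and 5-hydroxyfuran-2(5H)-one, is taken as a purchasable building block; the configuration it imposes on C4 serves only as a relay to C3 and is inverted on purpose in step 7.

Step 1
Reactants: 1 3,4,5-trimethoxybenzaldehyde; 2 propane-1,3-dithiol
Product: 3 2-(3,4,5-trimethoxyphenyl)-1,3-dithiane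
Conditions: BF3·OEt2 (cat.), CH2Cl2, 0 °C to rt
Reagents that add atoms: none
Why: Lewis-acid-catalysed dithioacetalisation of an aromatic aldehyde is routine and turns the future ketone carbon into an acyl-anion equivalent (Corey–Seebach umpolung); no stereocentre is formed.

Step 2
Reactants: 3 2-(3,4,5-trimethoxyphenyl)-1,3-dithiane; 4 (5R)-5-{[(1R,2S,5R)-5-methyl-2-(propan-2-yl)cyclohexyl]oxy}furan-2(5H)-one; 5 3,4-dimethoxybenzaldehyde
Product: 8 (3S,4R,5R)-3-[(3,4-dimethoxyphenyl)(hydroxy)methyl]-5-{[(1R,2S,5R)-5-methyl-2-(propan-2-yl)cyclohexyl]oxy}-4-[2-(3,4,5-trimethoxyphenyl)-1,3-dithian-2-yl]oxolan-2-one (both epimers at the carbinol carbon), via lithiated dithiane 6 (not isolated), via lithium lactone enolate 7 (not isolated)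
Conditions: n-BuLi, THF, −78 to −20 °C; then 4, −78 °C; then 5, −78 °C; aq. NH4Cl
Reagents that add atoms: none
Why: Tandem Michael addition–aldol reaction of a Corey–Seebach acyl-anion equivalent: 6 should add to C4 of the butenolide from the face opposite the menthyloxy group on C5 (acetal control, setting the future oxolane C4), and enolate 7 should be trapped by the aldehyde anti to this new bulky group (setting the future C3); the carbinol centre is not controlled and ceases to be a stereocentre in step 4.

Step 3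
Reactants: 8 (3S,4R,5R)-3-[(3,4-dimethoxyphenyl)(hydroxy)methyl]-5-(menthyloxy)-4-[2-(3,4,5-trimethoxyphenyl)-1,3-dithian-2-yl]oxolan-2-one
Product: 9 (2R,3R)-2-[(3,4-dimethoxyphenyl)(hydroxy)methyl]-3-[2-(3,4,5-trimethoxyphenyl)-1,3-dithian-2-yl]butane-1,4-diol (both epimers at the carbinol carbon)
Conditions: LiAlH4, THF, 0 °C to rt; H2O, then aq. NaOH
Reagents that add atoms: none
Why: Hydride reduction of a lactone acetal: reduction of the lactone carbonyl opens the ring, the acetal carbon then loses menthoxide and is reduced as well, so both former ring carbons should end as CH2OH groups while the two stereocentres on the chain are carried through unchanged.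

Step 4
Reactants: 9 (2R,3R)-2-[(3,4-dimethoxyphenyl)(hydroxy)methyl]-3-[2-(3,4,5-trimethoxyphenyl)-1,3-dithian-2-yl]butane-1,4-diol
Product: 10 (2R,3R)-1-(3,4-dimethoxyphenyl)-4-hydroxy-2-(hydroxymethyl)-3-[2-(3,4,5-trimethoxyphenyl)-1,3-dithian-2-yl]butan-1-one
Conditions: activated MnO2, CH2Cl2, rt
Reagents that add atoms: none
Why: Chemoselective benzylic oxidation: MnO2 should oxidise the electron-rich benzylic secondary alcohol but not the saturated primary alcohols or the dithiane under neutral conditions, and both carbinol epimers converge on one ketone.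

Step 5
Reactants: 10 (2R,3R)-1-(3,4-dimethoxyphenyl)-4-hydroxy-2-(hydroxymethyl)-3-[2-(3,4,5-trimethoxyphenyl)-1,3-dithian-2-yl]butan-1-one
Product: 13 [(2R,3R,4R)-2-(3,4-dimethoxyphenyl)-4-[2-(3,4,5-trimethoxyphenyl)-1,3-dithian-2-yl]oxolan-3-yl]methanol (all-cis), via cyclic hemiketal 11 (not isolated), via oxolanylium ion 12 (not isolated)
Conditions: Et3SiH, BF3·OEt2, CH2Cl2, −78 °C; aq. NaHCO3 at −78 °C
Reagents that add atoms: none
Why: BF3 activates the aryl ketone, the hydroxyl oxygen that is γ to it adds to C2 to give hemiketal 11, BF3 then removes the hemiketal hydroxyl to give the 2-aryl oxolanylium ion 12 (stabilised by the para-methoxy group of the aryl ring), and Et3SiH transfers hydride to C2 irreversibly. The closest known reaction type is the Lewis acid/silane reductive etherification (ionic hydrogenation) of γ-hydroxy ketones and of 2-aryl lactols, which is used to make 2,3-cis-2-aryl oxolanes. The oxolane ring closes in the 5-exo-trig mode, by addition of oxygen to the carbonyl group. The only new stereocentre, C2, is controlled by the substrate: the hydroxymethyl group on C3 and the dithianyl group on C4 both sit on one face of the planar cation 12, hydride should enter from the open face, and the aryl group should therefore end cis to the C3 substituent. Two selectivities are needed: between the two primary hydroxyls, which ring size secures (the second hydroxyl could only form an oxetane), and kinetic control at C2 and C3, which −78 °C and excess silane should secure because hydride capture then outruns both loss of the proton at C3 and re-ionisation of the benzylic C–O bond of the product.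

Step 6
Reactants: 13 [(2R,3R,4R)-2-(3,4-dimethoxyphenyl)-4-[2-(3,4,5-trimethoxyphenyl)-1,3-dithian-2-yl]oxolan-3-yl]methanol
Product: 14 [(3R,4R,5R)-5-(3,4-dimethoxyphenyl)-4-(hydroxymethyl)oxolan-3-yl](3,4,5-trimethoxyphenyl)methanone (all-cis)
Conditions: iodine, NaHCO3, acetone–H2O, 0 °C
Reagents that add atoms: water, O
Why: Oxidative hydrolysis of a dithioketal: iodine activates sulfur, water attacks the thionium carbon and the dithiane leaves as the cyclic disulfide, under bicarbonate buffering that should spare the benzylic ether, the primary alcohol and the methoxyarenes; no stereocentre is touched.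

Step 7
Reactants: 14 [(3R,4R,5R)-5-(3,4-dimethoxyphenyl)-4-(hydroxymethyl)oxolan-3-yl](3,4,5-trimethoxyphenyl)methanone
Product: 15 [(3S,4R,5R)-5-(3,4-dimethoxyphenyl)-4-(hydroxymethyl)oxolan-3-yl](3,4,5-trimethoxyphenyl)methanone (target)
Conditions: DBU (cat.), CH2Cl2, rt
Reagents that add atoms: none
Why: Thermodynamic epimerisation α to a ketone (enolisation and reprotonation): only the aroyl-bearing carbon is acidic, and moving the aroyl group trans to the neighbouring hydroxymethyl group should relieve the all-cis strain, which inverts the relay centre to the configuration of the target while C2 and C3 stay as set.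

**Compound list**

1 | 3,4,5-trimethoxybenzaldehyde | COc1cc(C=O)cc(OC)c1OC | starting material
2 | propane-1,3-dithiol | SCCCS | starting material
3 | 2-(3,4,5-trimethoxyphenyl)-1,3-dithiane | COc1cc(C2SCCCS2)cc(OC)c1OC | intermediate
4 | (5R)-5-{[(1R,2S,5R)-5-methyl-2-(propan-2-yl)cyclohexyl]oxy}furan-2(5H)-one | O=C1C=C[C@H](O[C@@H]2C[C@H](C)CC[C@H]2C(C)C)O1 | starting material
5 | 3,4-dimethoxybenzaldehyde | COc1ccc(C=O)cc1OC | starting material
6 | 2-lithio-2-(3,4,5-trimethoxyphenyl)-1,3-dithiane (formed in the flask) | [Li]C1(SCCCS1)c1cc(OC)c(OC)c(OC)c1 | intermediate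
7 | lithium enolate of (4R,5R)-5-(menthyloxy)-4-[2-(3,4,5-trimethoxyphenyl)-1,3-dithian-2-yl]oxolan-2-one (formed in the flask; dithianyl trans to menthyloxy) | [Li]OC1=C[C@@H](C2(SCCCS2)c3cc(OC)c(OC)c(OC)c3)[C@H](O[C@@H]4C[C@H](C)CC[C@H]4C(C)C)O1 | intermediate
8 | (3S,4R,5R)-3-[(3,4-dimethoxyphenyl)(hydroxy)methyl]-5-{[(1R,2S,5R)-5-methyl-2-(propan-2-yl)cyclohexyl]oxy}-4-[2-(3,4,5-trimethoxyphenyl)-1,3-dithian-2-yl]oxolan-2-one (3,4-trans, 4,5-trans; both epimers at the carbinol carbon) | O=C1[C@H](C(O)c2ccc(OC)c(OC)c2)[C@@H](C3(SCCCS3)c4cc(OC)c(OC)c(OC)c4)[C@H](O[C@@H]5C[C@H](C)CC[C@H]5C(C)C)O1 | intermediate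
9 | (2R,3R)-2-[(3,4-dimethoxyphenyl)(hydroxy)methyl]-3-[2-(3,4,5-trimethoxyphenyl)-1,3-dithian-2-yl]butane-1,4-diol (both epimers at the carbinol carbon) | COc1ccc(C(O)[C@H]([C@H](CO)C2(SCCCS2)c3cc(OC)c(OC)c(OC)c3)CO)cc1OC | intermediate
10 | (2R,3R)-1-(3,4-dimethoxyphenyl)-4-hydroxy-2-(hydroxymethyl)-3-[2-(3,4,5-trimethoxyphenyl)-1,3-dithian-2-yl]butan-1-one | COc1ccc(C(=O)[C@H]([C@H](CO)C2(SCCCS2)c3cc(OC)c(OC)c(OC)c3)CO)cc1OC | intermediate
11 | (3R,4R)-2-(3,4-dimethoxyphenyl)-3-(hydroxymethyl)-4-[2-(3,4,5-trimethoxyphenyl)-1,3-dithian-2-yl]oxolan-2-ol (cyclic hemiketal, formed in the flask; both anomers; 3,4-cis) | COc1ccc(C2(O)OC[C@H](C3(SCCCS3)c4cc(OC)c(OC)c(OC)c4)[C@@H]2CO)cc1OC | intermediate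
12 | (3R,4R)-2-(3,4-dimethoxyphenyl)-3-(hydroxymethyl)-4-[2-(3,4,5-trimethoxyphenyl)-1,3-dithian-2-yl]oxolan-1-ylium (cyclic oxocarbenium ion, formed in the flask; 3,4-cis) | COc1ccc(C2=[O+]C[C@H](C3(SCCCS3)c4cc(OC)c(OC)c(OC)c4)[C@@H]2CO)cc1OC | intermediate
13 | [(2R,3R,4R)-2-(3,4-dimethoxyphenyl)-4-[2-(3,4,5-trimethoxyphenyl)-1,3-dithian-2-yl]oxolan-3-yl]methanol (aryl, hydroxymethyl and dithianyl groups all cis) | COc1ccc([C@@H]2OC[C@H](C3(SCCCS3)c4cc(OC)c(OC)c(OC)c4)[C@@H]2CO)cc1OC | intermediate
14 | [(3R,4R,5R)-5-(3,4-dimethoxyphenyl)-4-(hydroxymethyl)oxolan-3-yl](3,4,5-trimethoxyphenyl)methanone (all-cis) | COc1ccc([C@@H]2OC[C@H](C(=O)c3cc(OC)c(OC)c(OC)c3)[C@@H]2CO)cc1OC | intermediate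
15 | [(3S,4R,5R)-5-(3,4-dimethoxyphenyl)-4-(hydroxymethyl)oxolan-3-yl](3,4,5-trimethoxyphenyl)methanone (aryl cis to hydroxymethyl, aroyl trans to hydroxymethyl) | COc1ccc([C@@H]2OC[C@@H](C(=O)c3cc(OC)c(OC)c(OC)c3)[C@@H]2CO)cc1OC | target

Total step count: 7. Longest linear sequence: 7 steps (1 → 3 → 8 → 9 → 10 → 13 → 14 → 15).

**Steps most likely to fail**

Step 5. At the stage of the cation, loss of the proton at C3 could compete with hydride capture, and after reduction the benzylic C–O bond of the strained all-cis ring could re-ionise. Either process would erode the configuration at C3 or C2 and open the way to over-reduction. A diastereomer arising from proton loss at C3 would belong to the enantiomeric series of the final product and would have to be removed by chromatography at the stage of 13.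

Step 7. The epimerisation may stall because the hydroxymethyl oxygen closes onto the cis ketone and holds the material as a bicyclic hemiketal, so that little of the enolisable open form is present. The fallback sets out from 13. The primary hydroxyl is capped with TIPSCl and imidazole to give the silyl ether F1, and dithiane hydrolysis with iodine and NaHCO3 gives the all-cis silyloxy ketone F2, which cannot form a hemiketal. DBU should convert it into the trans silyloxy ketone F3, and HF·pyridine removes the silyl group. The fallback comes back to the route at 15.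

Step 4. The oxidation may not stop cleanly: the sulfur atoms may be oxidised, or the new β-hydroxy ketone may lose water or formaldehyde (retro-aldol cleavage) on the oxidant surface. The fallback sets out from 9. Both primary hydroxyls are silylated selectively with TBSCl and imidazole to give the bis-silyl ether F4, and the remaining benzylic alcohol is oxidised by Parikh–Doering oxidation (SO3·pyridine, DMSO, i-Pr2NEt) to the bis-silyl ketone F5. The ring is then closed by the silyl-ether variant of the same reductive etherification (Et3SiH, catalytic TMSOTf, CH2Cl2, −78 °C), in which only the silyloxy oxygen γ to the ketone can cyclise, to give the silyl ether F6. TBAF releases the alcohol, and the fallback comes back to the route at 13.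

**Further compounds**

F1 | step 7 | {[(2R,3R,4R)-2-(3,4-dimethoxyphenyl)-4-[2-(3,4,5-trimethoxyphenyl)-1,3-dithian-2-yl]oxolan-3-yl]methoxy}tri(propan-2-yl)silane (all-cis) | COc1ccc([C@@H]2OC[C@H](C3(SCCCS3)c4cc(OC)c(OC)c(OC)c4)[C@@H]2CO[Si](C(C)C)(C(C)C)C(C)C)cc1OC
F2 | step 7 | [(3R,4R,5R)-5-(3,4-dimethoxyphenyl)-4-{[tri(propan-2-yl)silyloxy]methyl}oxolan-3-yl](3,4,5-trimethoxyphenyl)methanone (all-cis) | COc1ccc([C@@H]2OC[C@H](C(=O)c3cc(OC)c(OC)c(OC)c3)[C@@H]2CO[Si](C(C)C)(C(C)C)C(C)C)cc1OC
F3 | step 7 | [(3S,4R,5R)-5-(3,4-dimethoxyphenyl)-4-{[tri(propan-2-yl)silyloxy]methyl}oxolan-3-yl](3,4,5-trimethoxyphenyl)methanone (aroyl trans to silyloxymethyl) | COc1ccc([C@@H]2OC[C@@H](C(=O)c3cc(OC)c(OC)c(OC)c3)[C@@H]2CO[Si](C(C)C)(C(C)C)C(C)C)cc1OC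
F4 | step 4 | (2R,3R)-4-[tert-butyl(dimethyl)silyloxy]-2-{[tert-butyl(dimethyl)silyloxy]methyl}-1-(3,4-dimethoxyphenyl)-3-[2-(3,4,5-trimethoxyphenyl)-1,3-dithian-2-yl]butan-1-ol (both epimers at the carbinol carbon) | COc1ccc(C(O)[C@H]([C@H](CO[Si](C)(C)C(C)(C)C)C2(SCCCS2)c3cc(OC)c(OC)c(OC)c3)CO[Si](C)(C)C(C)(C)C)cc1OC
F5 | step 4 | (2R,3R)-4-[tert-butyl(dimethyl)silyloxy]-2-{[tert-butyl(dimethyl)silyloxy]methyl}-1-(3,4-dimethoxyphenyl)-3-[2-(3,4,5-trimethoxyphenyl)-1,3-dithian-2-yl]butan-1-one | COc1ccc(C(=O)[C@H]([C@H](CO[Si](C)(C)C(C)(C)C)C2(SCCCS2)c3cc(OC)c(OC)c(OC)c3)CO[Si](C)(C)C(C)(C)C)cc1OC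
F6 | step 4 | tert-butyl{[(2R,3R,4R)-2-(3,4-dimethoxyphenyl)-4-[2-(3,4,5-trimethoxyphenyl)-1,3-dithian-2-yl]oxolan-3-yl]methoxy}dimethylsilane (all-cis) | COc1ccc([C@@H]2OC[C@H](C3(SCCCS3)c4cc(OC)c(OC)c(OC)c4)[C@@H]2CO[Si](C)(C)C(C)(C)C)cc1OC
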